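The target is cut by a retro-Diels–Alder across C14–C15′ and C2–C4′ into the dienophile 8β-hydroxydehydrozaluzanin C and a 5-epi guaianolide dienone. The cyclopentenone C1–C5 of that dienone, fused to the cycloheptane (C1, C5–C10) that carries the trans C6/C7 lactone, is not assembled as a five-membered ring: it results from photochemical contraction of the cross-conjugated cyclohexadienone ring A (C1–C5, C10) of a eudesmanolide, which in the same operation expands ring B to the cycloheptane and keeps the purchased C6/C7 stereocentres. The precursor is α-santonin, a 6/6-fused dienone lactone, irradiated in acetic acid.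

Key step: step 1

Remark on numbering: guaiane numbering is used throughout; primed locants belong to the 8-hydroxylated half.
Remark on the target: the given SMILES places H-5 β (cis to H-6) and H-10 α in the unprimed half and 8′-OH β; the route is built for exactly this configuration.
Remark on a starting material: deacylcynaropicrin (14) is assumed to be purchasable as a natural-product reagent; otherwise it is the saponification product of commercial cynaropicrin.
Remark on transient stereocentres: the epoxide and carbinol configurations at C1, C3 and C10 in 11–13 are drawn for β-face epoxidation; they are erased in steps 8 and 12, so either epimer serves.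

Step 1
Reactants: 1 α-santonin
Product: 2 O-acetylisophotosantonic lactone (10α-acetoxy-3-oxo-1αH,6βH,7αH,11βH-guai-4-en-12,6-olide)
Conditions: hν (medium-pressure Hg lamp, Pyrex), glacial AcOH, N2, 15–20 °C
Reagents that add atoms: acetic acid, CC(=O)O
Why: Santonin-type (type A) photorearrangement of a cross-conjugated cyclohexadienone: excitation and β,β′-bonding between C1 and C5 give a cyclopropyl oxyallyl zwitterion, which in acetic acid is protonated and opened at C5–C10, so that six-membered ring A contracts to the C1–C5 cyclopentenone while ring B gains C1 and becomes the cycloheptane, the C10 cation being captured by acetate. The closest known reaction is the classical conversion of α-santonin into isophotosantonic lactone itself. The five-membered ring is closed by transannular C1–C5 bonding inside ring A (through the bicyclo[3.1.0]hexanone), and the seven-membered ring is not closed but formed by cleavage of the shared C5–C10 bond. C1 (1α-H) is fixed because C10, tied to ring B, can only swing over the β-face of ring A, and C10 (10α-OAc) by entry of acetate anti to the departing C5–C10 bond; C6, C7 and C11 are untouched. The step needs hydroazulenone formation to win over the lumisantonin and spiro-ketone pathways, which the 4-methyl group (stabilising charge at C4 so that C5–C10 and not C1–C10 breaks) and the protic, nucleophilic solvent should secure.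

Step 2
Reactants: 2 O-acetylisophotosantonic lactone
Product: 3 3-oxo-6βH,7αH,11βH-guaia-1(10),4-dien-12,6-olide
Conditions: DBU, toluene, 60 °C
Reagents that add atoms: none
Why: Vinylogous E1cB elimination: DBU removes the γ-hydrogen at C1 of the enone and the dienolate expels the tertiary C10 acetate, so the alkene forms regiospecifically at C1–C10 (no other neighbour of C10 is acidified) and the two stereocentres made in step 1 are traded for a defined tetrasubstituted Δ1(10) olefin.

Step 3
Reactants: 3 3-oxo-guaia-1(10),4-dien-12,6-olide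
Product: 4 3α-hydroxy-6βH,7αH,11βH-guaia-1(10),4-dien-12,6-olide ((3R)-carbinol)
Conditions: (S)-Me-CBS (0.2 equiv), catecholborane, toluene, −78 °C; aqueous work-up
Reagents that add atoms: none
Why: Corey–Bakshi–Shibata reduction: with the α-methyl-substituted alkenyl flank (C4) as the large group, the (S)-oxazaborolidine delivers hydride to the β-face of the C3 carbonyl (1,2-reduction only) and sets the 3α (R) carbinol under reagent control.

Step 4
Reactants: 4 3α-hydroxy-guaia-1(10),4-dien-12,6-olide
Product: 7 5βH,6βH,7αH,11βH-guaia-1(10),3-dien-12,6-olide, via N-(guaiadienolid-3β-yl)-N-(2-nitrobenzenesulfonyl)hydrazine 5 (not isolated), via 3β-diazenyl-guaia-1(10),4-dien-12,6-olide 6 (not isolated)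
Conditions: PPh3, DEAD, 2-nitrobenzenesulfonylhydrazine (NBSH), N-methylmorpholine, −30 °C, then 23 °C
Reagents that add atoms: none
Why: Myers reductive 1,3-transposition: Mitsunobu displacement by NBSH inverts C3 (3β-N), loss of sulfinic acid gives the monoalkyl diazene, and its suprafacial retro-ene loss of N2 hands the N–H hydrogen to the β-face of C5 while the alkene moves to C3–C4, so the reagent-set C3 centre is relayed into 5β-H (cis to H-6).

Step 5
Reactants: 7 5βH-guaia-1(10),3-dien-12,6-olide
Product: 8 11β-phenylseleno-5βH,6βH,7αH-guaia-1(10),3-dien-12,6-olide (13-methyl α)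
Conditions: LDA, THF, −78 °C; then PhSeBr, −78 °C
Reagents that add atoms: phenylselenenyl bromide, Br[Se]c1ccccc1
Why: α-Selenenylation of the lactone lithium enolate (only C11–H is acidic enough for LDA); the electrophile is expected on the β-face, trans to H-7, the arrangement that later allows elimination only toward the methyl group.

Step 6
Reactants: 8 11β-phenylseleno-5βH-guaia-1(10),3-dien-12,6-olide
Product: 11 1β,10β:3β,4β-diepoxy-5βH,6βH,7αH-guai-11(13)-en-12,6-olide, via the selenoxide of 8 9 (not isolated), via 5βH-guaia-1(10),3,11(13)-trien-12,6-olide 10 (not isolated)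
Conditions: mCPBA (4.3 equiv), CH2Cl2, −78 °C → 0 °C; aq. NaHCO3/Na2S2O3 work-up
Reagents that add atoms: 3-chloroperoxybenzoic acid, OOC(=O)c1cccc(Cl)c1
Why: Selenide oxidation and syn-selenoxide elimination toward C13 (Grieco α-methylenation) unveil the α-methylene lactone, and the excess peracid then epoxidises the tetrasubstituted Δ1(10) and trisubstituted Δ3 alkenes (Prilezhaev) on the face of H-5, anti to C6, leaving the electron-poor exocyclic lactone alkene untouched.

Step 7
Reactants: 11 1β,10β:3β,4β-diepoxy-5βH-guai-11(13)-en-12,6-olide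
Product: 12 1β,3β-dihydroxy-5βH,6βH,7αH-guaia-4(15),10(14),11(13)-trien-12,6-olide
Conditions: Et2AlTMP (from Et2AlCl and LiTMP, 6 equiv), toluene, 0 °C → rt; Rochelle salt work-up
Reagents that add atoms: none
Why: Yamamoto epoxide-to-allylic-alcohol isomerisation: aluminium-bound epoxide oxygen and amide remove a syn β-hydrogen through a cyclic transition state with the usual preference for the unhindered methyl groups, so both exocyclic methylenes (C4=C15 and C10=C14) arise in one operation with the oxygens left on C3 and C1.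

Step 8
Reactants: 12 1β,3β-dihydroxy-5βH-guaia-4(15),10(14),11(13)-trien-12,6-olide
Product: 13 1β-hydroxy-3-oxo-5βH,6βH,7αH-guaia-4(15),10(14),11(13)-trien-12,6-olide
Conditions: activated MnO2, CH2Cl2, 0 °C → rt; used without delay
Reagents that add atoms: none
Why: Chemoselective MnO2 oxidation of the secondary allylic alcohol to the exo-methylene enone; the tertiary C1 alcohol cannot be oxidised and is kept as the latent C1=C2 double bond.

Step 9
Reactants: 14 deacylcynaropicrin
Product: 15 8α-hydroxydehydrozaluzanin C (8α-hydroxy-3-oxo-1αH,5αH,6βH,7αH-guaia-4(15),10(14),11(13)-trien-12,6-olide)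
Conditions: activated MnO2, CH2Cl2, rt
Reagents that add atoms: none
Why: MnO2 oxidises only the allylic C3′ alcohol (next to C4′=C15′) and leaves the non-allylic 8α-alcohol; no stereocentre changes.

Step 10
Reactants: 15 8α-hydroxydehydrozaluzanin C
Product: 16 8β-picolinoyloxy-3-oxo-1αH,5αH,6βH,7αH-guaia-4(15),10(14),11(13)-trien-12,6-olide
Conditions: PPh3, DIAD, picolinic acid, THF, 0 °C → rt
Reagents that add atoms: picolinic acid, OC(=O)c1ccccn1
Why: Mitsunobu esterification: SN2 displacement of the C8′ alkoxyphosphonium by picolinate inverts the equatorial 8α-alcohol to the 8β-ester; the acid is strong enough for a hindered secondary alcohol and its ester can later be removed without base.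

Step 11
Reactants: 16 8β-picolinate
Product: 17 8β-hydroxydehydrozaluzanin C (8β-hydroxy-3-oxo-1αH,5αH,6βH,7αH-guaia-4(15),10(14),11(13)-trien-12,6-olide)
Conditions: Cu(OAc)2·H2O (0.3 equiv), MeOH/CH2Cl2, rt
Reagents that add atoms: none
Why: Cu(II)-chelation-assisted methanolysis of the picolinate (acyl–oxygen cleavage, so C8′ keeps its β configuration) under essentially neutral conditions that should spare both exocyclic Michael acceptors.

Step 12
Reactants: 13 1β-hydroxy-3-oxo-5βH-guaia-4(15),10(14),11(13)-trien-12,6-olide; 17 8β-hydroxydehydrozaluzanin C (3 equiv, excess recovered)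
Product: 19 Diels–Alder adduct (Δ1(10), 2α-H, 5β-H; new bonds C2–C4′ and C14–C15′; C2 on the α-face of the primed cyclopentanone), via 3-oxo-5βH-guaia-1,4(15),10(14),11(13)-tetraen-12,6-olide 18 (not isolated)
Conditions: 13, Martin sulfurane (1.0 equiv), CH2Cl2, −50 °C, 10 min; then 17, −50 °C → rt, dark, Ar
Reagents that add atoms: none
Why: Martin-sulfurane dehydration of the tertiary β-hydroxy ketone (loss toward the acidic C2–H) releases dienone 18, whose s-cis C2=C1–C10=C14 diene adds to the exocyclic enone C4′=C15′ of 17 in an intermolecular Diels–Alder reaction with the orientation established for this diene/dienophile pair (C14–C15′ and C2–C4′); the dienophile is attacked on its convex α-face (side of H-1′/H-5′), which sets the spiro centre C4′, and the diene on its β-face, anti to C6 that the 5β-H geometry holds below the dienone plane, which places H-2 on the α-face.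

Step 13
Reactants: 19 Diels–Alder adduct
Product: 20 target (CNP0178208.1)
Conditions: DABCO (0.2 equiv), degassed benzene, rt, Ar, dark
Reagents that add atoms: none
Why: Amine-mediated 1,3-prototropic shift of the β,γ-unsaturated ketone into conjugation: the doubly activated, α-oriented C2–H is removed and returned within the ammonium dienolate ion pair to the same α-face at C10 (suprafacial), setting 10α-H, while the weak base, short contact and exclusion of oxygen should leave the γ-hydrogens at C5 and C10 of the product in place and prevent C10 oxygenation.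

Compound list
1 | α-santonin | C[C@@H]1C(=O)O[C@@H]2C3=C(C)C(=O)C=C[C@]3(C)CC[C@@H]12 | starting material
2 | O-acetylisophotosantonic lactone (10α-acetoxy-3-oxo-1αH-guai-4-en-12,6-olide) | C[C@@H]1C(=O)O[C@@H]2C3=C(C)C(=O)C[C@H]3[C@](C)(OC(C)=O)CC[C@@H]12 | intermediate
3 | 3-oxo-guaia-1(10),4-dien-12,6-olide | C[C@@H]1C(=O)O[C@@H]2C3=C(C)C(=O)CC3=C(C)CC[C@@H]12 | intermediate
4 | 3α-hydroxy-guaia-1(10),4-dien-12,6-olide | C[C@@H]1C(=O)O[C@@H]2C3=C(C)[C@H](O)CC3=C(C)CC[C@@H]12 | intermediate
5 | N-(guaia-1(10),4-dien-12,6-olid-3β-yl)-N-(2-nitrobenzenesulfonyl)hydrazine | C[C@@H]1C(=O)O[C@@H]2C3=C(C)[C@@H](N(N)S(=O)(=O)c4ccccc4[N+](=O)[O-])CC3=C(C)CC[C@@H]12 | intermediate (not isolated)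
6 | 3β-diazenyl-guaia-1(10),4-dien-12,6-olide | C[C@@H]1C(=O)O[C@@H]2C3=C(C)[C@@H](N=N)CC3=C(C)CC[C@@H]12 | intermediate (not isolated)
7 | 5βH-guaia-1(10),3-dien-12,6-olide (5-epi-11β,13-dihydrokauniolide) | C[C@@H]1C(=O)O[C@@H]2[C@@H]3C(C)=CCC3=C(C)CC[C@@H]12 | intermediate
8 | 11β-phenylseleno-5βH-guaia-1(10),3-dien-12,6-olide | C[C@]1([Se]c2ccccc2)C(=O)O[C@@H]2[C@@H]3C(C)=CCC3=C(C)CC[C@@H]12 | intermediate
9 | selenoxide of 8 | C[C@]1([Se](=O)c2ccccc2)C(=O)O[C@@H]2[C@@H]3C(C)=CCC3=C(C)CC[C@@H]12 | intermediate (not isolated)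
10 | 5βH-guaia-1(10),3,11(13)-trien-12,6-olide (5-epi-kauniolide) | C=C1C(=O)O[C@@H]2[C@@H]3C(C)=CCC3=C(C)CC[C@@H]12 | intermediate (not isolated)
11 | 1β,10β:3β,4β-diepoxy-5βH-guai-11(13)-en-12,6-olide | C=C1C(=O)O[C@@H]2[C@@H]3[C@@]4(C)O[C@H]4C[C@@]35O[C@@]5(C)CC[C@@H]12 | intermediate
12 | 1β,3β-dihydroxy-5βH-guaia-4(15),10(14),11(13)-trien-12,6-olide | C=C1C(=O)O[C@@H]2[C@@H]3C(=C)[C@@H](O)C[C@]3(O)C(=C)CC[C@@H]12 | intermediate
13 | 1β-hydroxy-3-oxo-5βH-guaia-4(15),10(14),11(13)-trien-12,6-olide | C=C1C(=O)O[C@@H]2[C@@H]3C(=C)C(=O)C[C@]3(O)C(=C)CC[C@@H]12 | intermediate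
14 | deacylcynaropicrin (3β,8α-dihydroxy-guaia-4(15),10(14),11(13)-trien-12,6-olide) | C=C1[C@@H](O)C[C@H]2C(=C)C[C@H](O)[C@H]3C(=C)C(=O)O[C@@H]3[C@H]21 | starting material
15 | 8α-hydroxydehydrozaluzanin C | C=C1C(=O)C[C@H]2C(=C)C[C@H](O)[C@H]3C(=C)C(=O)O[C@@H]3[C@H]21 | intermediate
16 | 8β-picolinoyloxy-dehydrozaluzanin C | C=C1C(=O)C[C@H]2C(=C)C[C@@H](OC(=O)c4ccccn4)[C@H]3C(=C)C(=O)O[C@@H]3[C@H]21 | intermediate
17 | 8β-hydroxydehydrozaluzanin C | C=C1C(=O)C[C@H]2C(=C)C[C@@H](O)[C@H]3C(=C)C(=O)O[C@@H]3[C@H]21 | intermediate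
18 | 3-oxo-5βH-guaia-1,4(15),10(14),11(13)-tetraen-12,6-olide | C=C1C(=O)O[C@@H]2[C@@H]3C(=C)C(=O)C=C3C(=C)CC[C@@H]12 | intermediate (not isolated)
19 | Diels–Alder adduct (Δ1(10), 2α-H) | C=C1C(=O)[C@@H]2C3=C(CC[C@H]4C(=C)C(=O)O[C@@H]4[C@H]13)CC[C@]21C(=O)C[C@H]2C(=C)C[C@@H](O)[C@H]3C(=C)C(=O)O[C@@H]3[C@H]21 | intermediate
20 | CNP0178208.1 | C=C1C(=O)C2=C3[C@H](CC[C@H]4C(=C)C(=O)O[C@@H]4[C@H]13)CC[C@]21C(=O)C[C@H]2C(=C)C[C@@H](O)[C@H]3C(=C)C(=O)O[C@@H]3[C@H]21 | target

Total step count: 13. Longest linear sequence: 10 (steps 1–8, 12, 13).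

Steps most likely to fail

1. Step 12. The transient dienone is both diene and dienophile, so self-cycloaddition can outrun the cross-cycloaddition, and the dehydrating agent cannot be left in contact with the free C8′ hydroxyl, which forces the diene to be generated all at once. The fallback sets out from 13 and the ester 16. Martin sulfurane is added slowly to 13 in the presence of a large excess of 16, whose hydroxyl is masked, so the diene stays at low stationary concentration beside its partner. This should give the picolinate of the Diels–Alder adduct F1. DABCO-mediated conjugation as in step 13 then gives the picolinate of the target F2, and neutral Cu(OAc)2/MeOH cleavage returns to the route at 20.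

2. Step 4. The activated alcohol is dienylic, so ionisation or β-elimination (toward a fulvene) and partial SN1 loss of stereospecificity at C3, and hence at C5, may compete with the SN2 displacement. The fallback sets out from 3. The electron-rich Δ1(10) alkene is epoxidised first with mCPBA (the enone alkene is inert) to give 1β,10β-epoxy-3-oxo-guai-4-en-12,6-olide F3. CBS reduction gives the now simply allylic 3α-alcohol F4, and the same Myers transposition gives 1β,10β-epoxy-5βH-guai-3-en-12,6-olide F5. LDA/PhSeBr gives its 11β-phenylselenide F6, and mCPBA (selenoxide elimination plus Δ3 epoxidation) returns to the route at 11. An α-epoxide would serve equally, since C1 is erased in step 12.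

3. Step 7. The aluminium amide may deprotonate the α-methylene lactone at C7 (drift of the exocyclic alkene into the ring) or attack it, and may abstract ring hydrogens instead of methyl hydrogens. The fallback sets out from 11. The lactone alkene is masked as its dimethylamine Michael adduct, the 13-dimethylamino-11βH diepoxide F7. Et2AlTMP isomerisation on this saturated lactone gives the 13-dimethylamino diol F8. Quaternisation with MeI gives the trimethylammonium iodide F9, and NaHCO3-induced elimination returns to the route at 12.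

Further compounds
F1 | step 12 | 8′β-picolinate of Diels–Alder adduct 19 | C=C1C(=O)[C@@H]2C3=C(CC[C@H]4C(=C)C(=O)O[C@@H]4[C@H]13)CC[C@]21C(=O)C[C@H]2C(=C)C[C@@H](OC(=O)c4ccccn4)[C@H]3C(=C)C(=O)O[C@@H]3[C@H]21
F2 | step 12 | 8′β-picolinate of target 20 | C=C1C(=O)C2=C3[C@H](CC[C@H]4C(=C)C(=O)O[C@@H]4[C@H]13)CC[C@]21C(=O)C[C@H]2C(=C)C[C@@H](OC(=O)c4ccccn4)[C@H]3C(=C)C(=O)O[C@@H]3[C@H]21
F3 | step 4 | 1β,10β-epoxy-3-oxo-guai-4-en-12,6-olide | C[C@@H]1C(=O)O[C@@H]2C3=C(C)C(=O)C[C@@]34O[C@@]4(C)CC[C@@H]12
F4 | step 4 | 1β,10β-epoxy-3α-hydroxy-guai-4-en-12,6-olide | C[C@@H]1C(=O)O[C@@H]2C3=C(C)[C@H](O)C[C@@]34O[C@@]4(C)CC[C@@H]12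
F5 | step 4 | 1β,10β-epoxy-5βH-guai-3-en-12,6-olide | C[C@@H]1C(=O)O[C@@H]2[C@@H]3C(C)=CC[C@@]34O[C@@]4(C)CC[C@@H]12
F6 | step 4 | 11β-phenylseleno-1β,10β-epoxy-5βH-guai-3-en-12,6-olide | C[C@]1([Se]c2ccccc2)C(=O)O[C@@H]2[C@@H]3C(C)=CC[C@@]34O[C@@]4(C)CC[C@@H]12
F7 | step 7 | 13-dimethylamino-1β,10β:3β,4β-diepoxy-5βH,11βH-guaian-12,6-olide | CN(C)C[C@@H]1C(=O)O[C@@H]2[C@@H]3[C@@]4(C)O[C@H]4C[C@@]35O[C@@]5(C)CC[C@@H]12
F8 | step 7 | 13-dimethylamino-1β,3β-dihydroxy-5βH,11βH-guaia-4(15),10(14)-dien-12,6-olide | CN(C)C[C@@H]1C(=O)O[C@@H]2[C@@H]3C(=C)[C@@H](O)C[C@]3(O)C(=C)CC[C@@H]12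
F9 | step 7 | 13-trimethylammonio-1β,3β-dihydroxy-5βH,11βH-guaia-4(15),10(14)-dien-12,6-olide iodide | C[N+](C)(C)C[C@@H]1C(=O)O[C@@H]2[C@@H]3C(=C)[C@@H](O)C[C@]3(O)C(=C)CC[C@@H]12.[I-]
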